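**Strategy**

Ring B is taken apart first (C4=C5 by Horner–Wadsworth–Emmons closure, C7=C7a by dehydrogenation), which leaves ring A alone: an oxolane with aryl at C2, methyl at C3 and an all-carbon centre C3a carrying allyl and the C4 formyl group (benzofuran numbering). That 3-formyloxolane pattern is what a Prins–pinacol ring contraction delivers. In one operation it joins 3,4,5-trimethoxybenzaldehyde to a (3R,5Z)-5-allyl-3,4-dioxygenated hept-5-enoate, forms O1–C2, C2–C3 and C3a–C7a, closes ring A and sets C2, C3 and C3a from the malate-derived centre C7a. The precursor is that diol ester as its bis(triethylsilyl) ether, the alkene methyl cis to the carbinol carbon.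

Key step: step 7

**Remarks on the chemistry (assumptions and corrections)**

- Atom labels C2 to C7a follow the benzofuran numbering of the target in every Why line.
- By oxolane numbering the key-step product carries the acetate arm on C2, allyl and formyl on C3, methyl on C4 and aryl on C5. It is therefore the 3-allyl-3-formyl-4-methyl-5-aryl compound; a 4-allyl-4-formyl-3-methyl name would put the quaternary carbon next to the aryl-bearing carbon, which the connectivity excludes.
- A free 3,4-dihydroxy methyl ester is a γ-hydroxy ester and would close to the butanolide, whose ring oxygen can no longer enter the acetal. The diol is therefore never set free: it is carried as its bis(triethylsilyl) ether, and the acetal is made directly from the two silyl ethers.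
- The carbinol carbon C4 of the heptenoate becomes the formyl carbon, so it is carried as a mixture of epimers.
- The target is (2R,3S,3aS); dimethyl (R)-malate supplies the matching (R) centre.

**Route**

Step 1
Reactants: 1 dimethyl (R)-malate
Product: 2 methyl (R)-3,4-dihydroxybutanoate
Conditions: BH3·SMe2, NaBH4 (cat.), THF, 0 °C → rt; MeOH
Reagents that add atoms: none
Why: Hydroxyl-directed borane reduction: the α-hydroxy ester is reduced through its cyclic oxyborane while the distal ester stays, and the stereocentre is not touched.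

Step 2
Reactants: 2 methyl (R)-3,4-dihydroxybutanoate
Product: 3 methyl (R)-3,4-bis(triethylsilyloxy)butanoate
Conditions: TESCl, imidazole, DMF, 0 °C → rt
Reagents that add atoms: chlorotriethylsilane, CC[Si](Cl)(CC)CC
Why: Standard silyl chloride/imidazole silylation; the primary hydroxyl reacts first, which removes the only hydroxyl able to lactonize.

Step 3
Reactants: 3 methyl (R)-3,4-bis(triethylsilyloxy)butanoate
Product: 4 methyl (R)-4-oxo-3-(triethylsilyloxy)butanoate
Conditions: (COCl)2, DMSO, CH2Cl2, −78 → −30 °C; Et3N, −78 → 0 °C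
Reagents that add atoms: none
Why: Swern oxidation with selective oxidative desilylation: only the primary triethylsilyl ether is converted into the alkoxysulfonium salt and oxidized, and the cold amine step should leave the α-silyloxy stereocentre intact (the aldehyde is used at once).

Step 4
Reactants: 4 methyl (R)-4-oxo-3-(triethylsilyloxy)butanoate; 5 prop-1-ynylmagnesium bromide
Product: 7 methyl (3R,4RS)-3,4-bis(triethylsilyloxy)hept-5-ynoate, via bromomagnesium alkoxide 6 (not isolated)
Conditions: CH3C≡CMgBr, THF, −78 °C; then TESOTf, −78 → −40 °C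
Reagents that add atoms: prop-1-ynylmagnesium bromide (5), CC#C[Mg]Br; triethylsilyl trifluoromethanesulfonate, CC[Si](CC)(CC)OS(=O)(=O)C(F)(F)F
Why: Alkynyl Grignard 1,2-addition to the aldehyde is far faster than attack on the ester at −78 °C, and silylation of the cold alkoxide by the silyl triflate forestalls lactonization; the new carbinol centre forms as an epimer mixture (Felkin-type bias), which is harmless because this carbon becomes the formyl group.

Step 5
Reactants: 7 methyl (3R,4RS)-3,4-bis(triethylsilyloxy)hept-5-ynoate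
Product: 8 methyl (3R,4RS,5E)-5-(tributylstannyl)-3,4-bis(triethylsilyloxy)hept-5-enoate
Conditions: Bu3SnH, PdCl2(PPh3)2 (cat.), THF, 0 °C → rt
Reagents that add atoms: tributyltin hydride, CCCC[SnH](CCCC)CCCC
Why: Palladium-catalysed syn-hydrostannation: H and Sn add to the same face, and tin should go to the alkyne carbon next to the oxygen-bearing carbon (inductive bias of propargylic ethers), which places CH3 cis to C4; any distal isomer would be removed by chromatography.

Step 6
Reactants: 8 methyl (3R,4RS,5E)-5-(tributylstannyl)-3,4-bis(triethylsilyloxy)hept-5-enoate; 9 allyl bromide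
Product: 10 methyl (3R,4RS,5Z)-5-allyl-3,4-bis(triethylsilyloxy)hept-5-enoate
Conditions: allyl bromide, Pd2(dba)3 (cat.), AsPh3, CuI, DMF, 45 °C
Reagents that add atoms: allyl bromide (9), C=CCBr
Why: Stille coupling (allyl bromide adds to zerovalent palladium, CuI-assisted transmetalation, reductive elimination) proceeds with retention at the alkenyl carbon, so the (Z) alkene with methyl cis to the carbinol carbon results.

Step 7
Reactants: 10 methyl (3R,4RS,5Z)-5-allyl-3,4-bis(triethylsilyloxy)hept-5-enoate; 11 3,4,5-trimethoxybenzaldehyde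
Product: 13 methyl 2-[(2R,3R,4S,5R)-3-allyl-3-formyl-4-methyl-5-(3,4,5-trimethoxyphenyl)oxolan-2-yl]acetate, via dioxolane acetal 12 (not isolated)
Conditions: 11, TMSOTf (cat.), CH2Cl2, −78 → −30 °C; then SnCl4, −78 → −23 °C; NaHCO3 (aq)
Reagents that add atoms: 3,4,5-trimethoxybenzaldehyde (11), COc1cc(C=O)cc(OC)c1OC
Why: Silyl triflate-catalysed condensation of the two silyl ethers with 11 (acetalization of silyl ethers) gives dioxolane 12, which SnCl4 opens reversibly; only the oxocarbenium ion on the oxygen of C7a can reach the alkene, whose CH(CH3) terminus (C3) attacks C2 while C7a migrates from the carbinol carbon to the developing tertiary cation at C3a and the tin-bound oxygen becomes the C4 formyl group. This is the Prins–pinacol ring contraction known for turning acetals of allylic 1,2-diols into 3-acyl and 3-formyl tetrahydrofurans. Ring A arises by a 6-endo-trig closure to an oxanyl cation that contracts by 1,2-alkyl shift to the five-membered ring. The closure runs through a chair with the aryl group of the (E)-oxocarbenium ion and the CH2CO2Me arm on C7a equatorial, so the (R) centre from 1 fixes C2; the (Z) alkene places its methyl group axial and sets C3 cis to aryl; C2 and the migrating C7a add to the same face of the former alkene, which sets C3a with formyl cis and allyl trans to methyl, and both C4 epimers of 10 converge. The step needs ring contraction to win over hydride shift from the carbinol carbon and over ionization of the benzylic C2–O1 bond, which the bond migration within the chair and temperatures at or below −23 °C should secure; the trisubstituted alkene is engaged in preference to the less nucleophilic terminal allyl alkene.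

Step 8
Reactants: 13 methyl 2-[(2R,3R,4S,5R)-3-allyl-3-formyl-4-methyl-5-(3,4,5-trimethoxyphenyl)oxolan-2-yl]acetate
Product: 14 methyl 2-[(2R,3R,4S,5R)-3-allyl-3-(dimethoxymethyl)-4-methyl-5-(3,4,5-trimethoxyphenyl)oxolan-2-yl]acetate
Conditions: HC(OMe)3, MeOH, PPTS (cat.), rt
Reagents that add atoms: trimethyl orthoformate, COC(OC)OC; methanol, CO
Why: Acid-catalysed acetalization with orthoformate as water scavenger masks the non-enolizable aldehyde under conditions mild enough for the benzylic ether of ring A and the ester.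

Step 9
Reactants: 14 methyl 2-[(2R,3R,4S,5R)-3-allyl-3-(dimethoxymethyl)-4-methyl-5-(3,4,5-trimethoxyphenyl)oxolan-2-yl]acetate; 15 diethyl (methoxymethyl)phosphonate
Product: 16 diethyl [(1RS)-3-[(2R,3R,4S,5R)-3-allyl-3-(dimethoxymethyl)-4-methyl-5-(3,4,5-trimethoxyphenyl)oxolan-2-yl]-1-methoxy-2-oxopropyl]phosphonate
Conditions: 15, LiN(i-Pr)2, THF, −78 °C; then 14, −78 → −20 °C; NH4Cl (aq)
Reagents that add atoms: diethyl (methoxymethyl)phosphonate (15), CCOP(=O)(COC)OCC
Why: Claisen-type acylation of the α-lithiated phosphonate by the methyl ester gives the β-ketophosphonate, which is deprotonated as it forms (hence excess anion) and so cannot react twice; the new phosphorus-bearing centre is a mixture that vanishes in the olefination.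

Step 10
Reactants: 16 diethyl [(1RS)-3-[(2R,3R,4S,5R)-3-allyl-3-(dimethoxymethyl)-4-methyl-5-(3,4,5-trimethoxyphenyl)oxolan-2-yl]-1-methoxy-2-oxopropyl]phosphonate
Product: 18 (2R,3S,3aS,7aR)-3a-allyl-5-methoxy-3-methyl-2-(3,4,5-trimethoxyphenyl)-3,3a,7,7a-tetrahydro-1-benzofuran-6(2H)-one, via keto aldehyde phosphonate 17 (not isolated)
Conditions: 1 M HCl, THF, rt; then Ba(OH)2·8H2O, rt
Reagents that add atoms: none
Why: Acetal hydrolysis frees the aldehyde, and hydroxide then triggers an intramolecular Horner–Wadsworth–Emmons reaction that forms C4=C5 and the six-membered ring B; this is possible because formyl and ketophosphonate arms are cis on ring A, and no stereocentre is created.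

Step 11
Reactants: 18 (2R,3S,3aS,7aR)-3a-allyl-5-methoxy-3-methyl-2-(3,4,5-trimethoxyphenyl)-3,3a,7,7a-tetrahydro-1-benzofuran-6(2H)-one
Product: 20 (2R,3S,3aS)-3a-allyl-5-methoxy-3-methyl-2-(3,4,5-trimethoxyphenyl)-3,3a-dihydro-1-benzofuran-6(2H)-one, via trimethylsilyl dienol ether 19 (not isolated)
Conditions: TMSOTf, Et3N, CH2Cl2, 0 °C; then Pd(OAc)2, MeCN, rt
Reagents that add atoms: none
Why: Saegusa–Ito oxidation: enolization is possible only toward C7, and Pd(OAc)2 palladates C7 of the silyloxydiene and eliminates the hydrogen on C7a to give the C7=C7a enone, which erases the relay stereocentre C7a and leaves C2, C3 and C3a untouched.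

**Compound list**

1 | dimethyl (R)-malate | COC(=O)C[C@@H](O)C(=O)OC | starting material
2 | methyl (R)-3,4-dihydroxybutanoate | COC(=O)C[C@@H](O)CO | intermediate
3 | methyl (R)-3,4-bis(triethylsilyloxy)butanoate | COC(=O)C[C@@H](O[Si](CC)(CC)CC)CO[Si](CC)(CC)CC | intermediate
4 | methyl (R)-4-oxo-3-(triethylsilyloxy)butanoate | COC(=O)C[C@@H](O[Si](CC)(CC)CC)C=O | intermediate
5 | prop-1-ynylmagnesium bromide | CC#C[Mg]Br | starting material
6 | bromomagnesium (3R,4RS)-1-methoxy-1-oxo-3-(triethylsilyloxy)hept-5-yn-4-olate | COC(=O)C[C@@H](O[Si](CC)(CC)CC)C(O[Mg]Br)C#CC | intermediate (not isolated)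
7 | methyl (3R,4RS)-3,4-bis(triethylsilyloxy)hept-5-ynoate | COC(=O)C[C@@H](O[Si](CC)(CC)CC)C(O[Si](CC)(CC)CC)C#CC | intermediate
8 | methyl (3R,4RS,5E)-5-(tributylstannyl)-3,4-bis(triethylsilyloxy)hept-5-enoate | COC(=O)C[C@@H](O[Si](CC)(CC)CC)C(O[Si](CC)(CC)CC)/C([Sn](CCCC)(CCCC)CCCC)=C\C | intermediate
9 | allyl bromide | C=CCBr | starting material
10 | methyl (3R,4RS,5Z)-5-allyl-3,4-bis(triethylsilyloxy)hept-5-enoate | COC(=O)C[C@@H](O[Si](CC)(CC)CC)C(O[Si](CC)(CC)CC)/C(CC=C)=C\C | intermediate (key-step precursor)
11 | 3,4,5-trimethoxybenzaldehyde | COc1cc(C=O)cc(OC)c1OC | starting material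
12 | methyl 2-[(2RS,4R,5RS)-5-[(2Z)-hexa-2,5-dien-3-yl]-2-(3,4,5-trimethoxyphenyl)-1,3-dioxolan-4-yl]acetate | COC(=O)C[C@H]1OC(c2cc(OC)c(OC)c(OC)c2)OC1/C(CC=C)=C\C | intermediate (not isolated)
13 | methyl 2-[(2R,3R,4S,5R)-3-allyl-3-formyl-4-methyl-5-(3,4,5-trimethoxyphenyl)oxolan-2-yl]acetate | C=CC[C@]1(C=O)[C@@H](CC(=O)OC)O[C@@H](c2cc(OC)c(OC)c(OC)c2)[C@H]1C | intermediate (key-step product)
14 | methyl 2-[(2R,3R,4S,5R)-3-allyl-3-(dimethoxymethyl)-4-methyl-5-(3,4,5-trimethoxyphenyl)oxolan-2-yl]acetate | C=CC[C@]1(C(OC)OC)[C@@H](CC(=O)OC)O[C@@H](c2cc(OC)c(OC)c(OC)c2)[C@H]1C | intermediate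
15 | diethyl (methoxymethyl)phosphonate | CCOP(=O)(COC)OCC | starting material
16 | diethyl [(1RS)-3-[(2R,3R,4S,5R)-3-allyl-3-(dimethoxymethyl)-4-methyl-5-(3,4,5-trimethoxyphenyl)oxolan-2-yl]-1-methoxy-2-oxopropyl]phosphonate | C=CC[C@]1(C(OC)OC)[C@@H](CC(=O)C(OC)P(=O)(OCC)OCC)O[C@@H](c2cc(OC)c(OC)c(OC)c2)[C@H]1C | intermediate
17 | diethyl [(1RS)-3-[(2R,3R,4S,5R)-3-allyl-3-formyl-4-methyl-5-(3,4,5-trimethoxyphenyl)oxolan-2-yl]-1-methoxy-2-oxopropyl]phosphonate | C=CC[C@]1(C=O)[C@@H](CC(=O)C(OC)P(=O)(OCC)OCC)O[C@@H](c2cc(OC)c(OC)c(OC)c2)[C@H]1C | intermediate (not isolated)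
18 | (2R,3S,3aS,7aR)-3a-allyl-5-methoxy-3-methyl-2-(3,4,5-trimethoxyphenyl)-3,3a,7,7a-tetrahydro-1-benzofuran-6(2H)-one | C=CC[C@]12C=C(OC)C(=O)C[C@H]1O[C@@H](c1cc(OC)c(OC)c(OC)c1)[C@H]2C | intermediate
19 | [(2R,3S,3aS,7aR)-3a-allyl-5-methoxy-3-methyl-2-(3,4,5-trimethoxyphenyl)-2,3,3a,7a-tetrahydro-1-benzofuran-6-yl]oxy(trimethyl)silane | C=CC[C@]12C=C(OC)C(O[Si](C)(C)C)=C[C@H]1O[C@@H](c1cc(OC)c(OC)c(OC)c1)[C@H]2C | intermediate (not isolated)
20 | (2R,3S,3aS)-3a-allyl-5-methoxy-3-methyl-2-(3,4,5-trimethoxyphenyl)-3,3a-dihydro-1-benzofuran-6(2H)-one (CNP0197140.1) | C=CC[C@]12C=C(OC)C(=O)C=C1O[C@@H](c1cc(OC)c(OC)c(OC)c1)[C@H]2C | target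

**Count**

Total step count: 11 steps.
Longest linear sequence: 11 steps, from 1 to 20.

**Steps most likely to fail, with fallbacks**

Step 7. The condensation of two hindered silyl ethers with the aldehyde may be slow or incomplete, so that silyl loss and lactonization, or ionization before a defined acetal exists, erode the cascade. The fallback sets out from 7 and comes back at 12. It installs the acetal before the cross-couplings and uses it as the diol protecting group, so that the cationic step starts from a purified dioxolane. Aldehyde 11 with HC(OMe)3, MeOH and PPTS gives 3,4,5-trimethoxybenzaldehyde dimethyl acetal F1. Alkyne 7 and F1 with camphorsulfonic acid in MeOH, then toluene, undergo silyl ether methanolysis and transacetalization (any lactone is reopened by methanol) to give methyl 2-[(4R,5RS)-5-(prop-1-yn-1-yl)-2-(3,4,5-trimethoxyphenyl)-1,3-dioxolan-4-yl]acetate F2. Hydrostannation as in step 5 gives methyl 2-[(4R,5RS)-5-[(1E)-1-(tributylstannyl)prop-1-en-1-yl]-2-(3,4,5-trimethoxyphenyl)-1,3-dioxolan-4-yl]acetate F3. Stille allylation as in step 6 gives 12 as an isolated compound, which is rearranged with SnCl4 alone at −78 to −23 °C to 13.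

Step 5. Regiocontrol in the hydropalladation may be poor, with tin delivered in part to the methyl-bearing carbon because two bulky silyloxy groups shield the proximal position. The fallback sets out from 4 and comes back at 8. It puts the regiochemistry under electronic control by running the hydrostannation on an ynone. Addition of 5 to 4 with a cold acetic acid quench gives methyl (3R,4RS)-4-hydroxy-3-(triethylsilyloxy)hept-5-ynoate F4, used at once. Dess–Martin periodinane (NaHCO3, CH2Cl2) gives methyl (3R)-4-oxo-3-(triethylsilyloxy)hept-5-ynoate F5. Bu3SnH with PdCl2(PPh3)2 adds syn with tin α to the carbonyl group to give methyl (3R,5E)-4-oxo-5-(tributylstannyl)-3-(triethylsilyloxy)hept-5-enoate F6. 1,2-Reduction with NaBH4 and CeCl3·7H2O in MeOH at −78 °C gives methyl (3R,4RS,5E)-4-hydroxy-5-(tributylstannyl)-3-(triethylsilyloxy)hept-5-enoate F7, which is silylated at once (TESOTf, 2,6-lutidine, −78 °C) to 8.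

Step 6. Transmetalation at the congested, fully substituted alkenyltin carbon may be slow, so that protodestannylation or allyl–allyl coupling takes over. The fallback sets out from 8 and comes back at 10. It reverses the polarity of the coupling. I2 in CH2Cl2 at 0 °C converts 8 with retention into methyl (3R,4RS,5E)-5-iodo-3,4-bis(triethylsilyloxy)hept-5-enoate F8, which adds readily to zerovalent palladium. Stille coupling of F8 with allyltributylstannane (Pd2(dba)3, AsPh3, DMF) then gives 10.

**Further compounds**

F1 | step 7 | 3,4,5-trimethoxybenzaldehyde dimethyl acetal | COC(OC)c1cc(OC)c(OC)c(OC)c1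
F2 | step 7 | methyl 2-[(4R,5RS)-5-(prop-1-yn-1-yl)-2-(3,4,5-trimethoxyphenyl)-1,3-dioxolan-4-yl]acetate | COC(=O)C[C@H]1OC(c2cc(OC)c(OC)c(OC)c2)OC1C#CC
F3 | step 7 | methyl 2-[(4R,5RS)-5-[(1E)-1-(tributylstannyl)prop-1-en-1-yl]-2-(3,4,5-trimethoxyphenyl)-1,3-dioxolan-4-yl]acetate | COC(=O)C[C@H]1OC(c2cc(OC)c(OC)c(OC)c2)OC1/C([Sn](CCCC)(CCCC)CCCC)=C\C
F4 | step 5 | methyl (3R,4RS)-4-hydroxy-3-(triethylsilyloxy)hept-5-ynoate | COC(=O)C[C@@H](O[Si](CC)(CC)CC)C(O)C#CC
F5 | step 5 | methyl (3R)-4-oxo-3-(triethylsilyloxy)hept-5-ynoate | COC(=O)C[C@@H](O[Si](CC)(CC)CC)C(=O)C#CC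
F6 | step 5 | methyl (3R,5E)-4-oxo-5-(tributylstannyl)-3-(triethylsilyloxy)hept-5-enoate | COC(=O)C[C@@H](O[Si](CC)(CC)CC)C(=O)/C([Sn](CCCC)(CCCC)CCCC)=C\C
F7 | step 5 | methyl (3R,4RS,5E)-4-hydroxy-5-(tributylstannyl)-3-(triethylsilyloxy)hept-5-enoate | COC(=O)C[C@@H](O[Si](CC)(CC)CC)C(O)/C([Sn](CCCC)(CCCC)CCCC)=C\C
F8 | step 6 | methyl (3R,4RS,5E)-5-iodo-3,4-bis(triethylsilyloxy)hept-5-enoate | COC(=O)C[C@@H](O[Si](CC)(CC)CC)C(O[Si](CC)(CC)CC)/C(I)=C\C
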